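**Strategy**

- Retrosynthesis first cuts the C3–Br bond (electrophilic bromination of the free N–H indole) and puts a sulfonyl group back on nitrogen.
- The benzo ring carries Br on C4 and C6 and H on C5 and C7. It is opened at the C5–C6 bond into a 1-bromovinyl arm (C4, C5) on pyrrole C3 and a 2,2-dibromovinyl arm (C7, C6) on pyrrole C2. The second bromine on C6 is the leaving group that aromatizes the ring as HBr, and this substitution pattern is what makes an electrocyclic benzannulation possible.
- The C4=C5 bromoalkene goes back to a C3 acetyl group and the C7=C6 dibromoalkene to a C2 formyl group. The acetyl carbon is attached by cutting the C3a–C4 bond (Stille coupling on N-tosylated 3-bromo-1H-pyrrole-2-carbaldehyde 1).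
- Forward: the pyrrole ring is bought intact, the arms are installed at C3 and then C2, the benzene ring is closed last by 6π electrocyclization with loss of HBr, and detosylation and C3 bromination finish.
- Stereochemistry: the target has no stereocenter. The two sp3 carbons of the transient dihydroindole (CH2 and CBr2) are erased on aromatization, and neither alkene terminus has a geometry to control.

Key step: step 5

Remark: Ts is 4-methylbenzenesulfonyl; 1 is taken to be a catalogue compound, and the carbons of the future benzo ring are given in indole numbering throughout.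

Step 1
Reactants: 1 3-bromo-1H-pyrrole-2-carbaldehyde
Product: 2 3-bromo-1-tosylpyrrole-2-carbaldehyde
Conditions: TsCl, Et3N, DMAP (cat.), CH2Cl2, 0 °C to rt
Reagents that add atoms: p-toluenesulfonyl chloride, Cc1ccc(cc1)S(Cl)(=O)=O
Why: N-sulfonylation of a pyrrole N–H acidified by the neighbouring formyl group is routine under DMAP catalysis, and the sulfonyl group both activates the C3 bromide toward oxidative addition and shields the pyrrole from acid and electrophiles in the later steps.

Step 2
Reactants: 2 3-bromo-1-tosylpyrrole-2-carbaldehyde; 3 tributyl(1-ethoxyvinyl)stannane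
Product: 5 3-acetyl-1-tosylpyrrole-2-carbaldehyde, via 3-(1-ethoxyvinyl)-1-tosylpyrrole-2-carbaldehyde 4 (not isolated)
Conditions: Pd(PPh3)4 (5 mol %), toluene, 100 °C; then 1 M aq HCl, THF, rt
Reagents that add atoms: tributyl(1-ethoxyvinyl)stannane (compound 3), CCOC(=C)[Sn](CCCC)(CCCC)CCCC; water, O
Why: Stille coupling at the C3–Br bond, which the ortho formyl and N-sulfonyl groups make electron-poor, should transfer the 1-ethoxyvinyl group from tin, and dilute acid then hydrolyses the enol ether to the methyl ketone without affecting the aldehyde or the sulfonamide.

Step 3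
Reactants: 5 3-acetyl-1-tosylpyrrole-2-carbaldehyde; 6 carbon tetrabromide
Product: 7 1-[2-(2,2-dibromovinyl)-1-tosylpyrrol-3-yl]ethanone
Conditions: 6, PPh3, Zn dust, CH2Cl2, rt (ylide preformed); then 5, 0 °C
Reagents that add atoms: carbon tetrabromide (compound 6), BrC(Br)(Br)Br
Why: In the Ramirez dibromoolefination (first stage of the Corey–Fuchs sequence) the weakly nucleophilic ylide Ph3P=CBr2 reacts with aldehydes far faster than with ketones, so at 0 °C only the formyl group should be olefinated, and preforming the ylide with zinc leaves no bromophosphonium salt to attack the enolizable ketone.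

Step 4
Reactants: 7 1-[2-(2,2-dibromovinyl)-1-tosylpyrrol-3-yl]ethanone
Product: 8 3-(1-bromovinyl)-2-(2,2-dibromovinyl)-1-tosylpyrrole
Conditions: P(OPh)3, Br2, CH2Cl2, −60 °C; then Et3N and 7, −60 °C to rt; cold work-up in the dark, used at once
Reagents that add atoms: bromine, BrBr
Why: Deoxygenative bromination of an enolizable aryl methyl ketone with the bromophosphonium salt from triphenyl phosphite and bromine (oxygen captured on phosphorus, bromide addition, amine-mediated elimination of triphenyl phosphate) is an established route from acetophenones to 1-bromoalkenes, and the reagent is formed before the substrate is added so that no free bromine meets the pyrrole or the dibromoalkene.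

Step 5
Reactants: 8 3-(1-bromovinyl)-2-(2,2-dibromovinyl)-1-tosylpyrrole
Product: 10 4,6-dibromo-1-tosylindole, via 4,6,6-tribromo-1-tosyl-5,6-dihydroindole 9 (not isolated)
Conditions: 2,6-lutidine (3 equiv), degassed o-dichlorobenzene (0.01 M), sealed tube, 160 °C, dark
Reagents that add atoms: none
Why: Proposed new method: heating should bring the conjugated triene made up of the dibromovinyl group, the pyrrole C2–C3 bond and the bromovinyl group into thermal disrotatory 6π electrocyclization, which joins the CH2 terminus (C5) to the CBr2 terminus (C6) and gives the non-aromatic dihydroindole 9; 9 holds an allylic bromide on C6 next to C5–H and in conjugation with nitrogen, so it should lose HBr at once and irreversibly to give the indole with bromine left on C4 and C6. The nearest precedent is the heat-induced electrocyclic ring closure of pyrroles and indoles bearing alkenyl groups on C2 and C3, which delivers indoles and carbazoles once the cyclohexadiene is dehydrogenated or a leaving group departs from a terminal carbon; what is new is a CBr2 terminus that gives up one bromine as HBr and keeps the other on the arene. The one ring formed is the six-membered carbocycle, closed across pyrrole C2–C3 by electrocyclic C5–C6 bond formation (6π, thermal, disrotatory). No stereocenter results, because the sp3 carbons of 9 are CH2 and CBr2 and both become sp2 in the elimination. The step needs ring closure to outrun polymerization, debromination and acid-induced decomposition: the low resonance energy of pyrrole and the unsubstituted CH2 terminus (only one bromine turns inward) keep the barrier within reach, the N-tosyl group damps the pyrrole and should turn the CBr2 terminus toward the C3 arm, aromatization by elimination spares the ring any oxidant, and high dilution, exclusion of oxygen and light and the lutidine buffer hold back the side reactions. Regiochemistry is not at issue, since the bromines on C4 and C6 are fixed by the carbon of each arm that carries them.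

Step 6
Reactants: 10 4,6-dibromo-1-tosylindole
Product: 11 4,6-dibromoindole
Conditions: Cs2CO3 (3 equiv), MeOH/THF (1:2), rt to 40 °C
Reagents that add atoms: none
Why: In this nucleophilic N-desulfonylation, methoxide generated by Cs2CO3 attacks sulfur and expels the indolide, a leaving group made better by the two ring bromines, while aryl bromides are inert to these conditions.

Step 7
Reactants: 11 4,6-dibromoindole
Product: 12 3,4,6-tribromoindole
Conditions: NBS (1.0 equiv), DMF, 0 °C, dark; cold neutral work-up
Reagents that add atoms: N-bromosuccinimide, O=C1CCC(=O)N1Br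
Why: Electrophilic aromatic substitution by NBS occurs at C3, the most nucleophilic position of an N–H indole, and the two ring bromines lower the reactivity enough that one equivalent should stop at monobromination; no stereocenter is formed.

**Compound list**

1 | 3-bromo-1H-pyrrole-2-carbaldehyde | O=Cc1[nH]ccc1Br | starting material
2 | 3-bromo-1-tosylpyrrole-2-carbaldehyde | O=Cc1c(Br)ccn1S(=O)(=O)c1ccc(C)cc1 | intermediate
3 | tributyl(1-ethoxyvinyl)stannane | CCOC(=C)[Sn](CCCC)(CCCC)CCCC | starting material
4 | 3-(1-ethoxyvinyl)-1-tosylpyrrole-2-carbaldehyde | CCOC(=C)c1ccn(S(=O)(=O)c2ccc(C)cc2)c1C=O | intermediate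
5 | 3-acetyl-1-tosylpyrrole-2-carbaldehyde | CC(=O)c1ccn(S(=O)(=O)c2ccc(C)cc2)c1C=O | intermediate
6 | carbon tetrabromide | BrC(Br)(Br)Br | starting material
7 | 1-[2-(2,2-dibromovinyl)-1-tosylpyrrol-3-yl]ethanone | CC(=O)c1ccn(S(=O)(=O)c2ccc(C)cc2)c1C=C(Br)Br | intermediate
8 | 3-(1-bromovinyl)-2-(2,2-dibromovinyl)-1-tosylpyrrole | C=C(Br)c1ccn(S(=O)(=O)c2ccc(C)cc2)c1C=C(Br)Br | intermediate
9 | 4,6,6-tribromo-1-tosyl-5,6-dihydroindole | BrC1=C2C=CN(S(=O)(=O)c3ccc(C)cc3)C2=CC(Br)(Br)C1 | intermediate
10 | 4,6-dibromo-1-tosylindole | Brc1cc(Br)c2ccn(S(=O)(=O)c3ccc(C)cc3)c2c1 | intermediate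
11 | 4,6-dibromoindole | Brc1cc(Br)c2cc[nH]c2c1 | intermediate
12 | 3,4,6-tribromoindole | Brc1cc(Br)c2c(Br)c[nH]c2c1 | target

Total step count: 7. Longest linear sequence: 7 steps (1 to 12); 3 and 6 are bought reagents.

**Steps most likely to fail**

Step 5. The triene may polymerize or lose bromine before it cyclizes, or the closure may be too slow because one bromine has to turn inward. The fallback uses known chemistry, sets out from 5 and comes back at 10. It runs the same C5–C6 electrocyclic closure in its established form, on a triene with no inward substituent and with dehydrogenation in place of elimination, while boron holds the C6 position. Aldehyde 5 would be olefinated chemoselectively by a Takai-type chromium olefination (Cl2CHBpin, CrCl2, LiI, THF) to 1-[1-tosyl-2-[(E)-2-(4,4,5,5-tetramethyl-1,3,2-dioxaborolan-2-yl)vinyl]pyrrol-3-yl]ethanone F1. The ketone would then be converted as in step 4 to 3-(1-bromovinyl)-1-tosyl-2-[(E)-2-(4,4,5,5-tetramethyl-1,3,2-dioxaborolan-2-yl)vinyl]pyrrole F2. Heating F2 in o-dichlorobenzene with DDQ present from the start, so that the dihydroindole is dehydrogenated before it can tautomerize and lose HBr, should give 4-bromo-6-(4,4,5,5-tetramethyl-1,3,2-dioxaborolan-2-yl)-1-tosylindole F3. CuBr2 in aqueous methanol at 80 °C would then exchange boron for bromine and return 10.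

Step 4. The bromophosphonium reagent may brominate or degrade the substrate, or the sensitive triene may not survive its own formation and isolation. The fallback sets out from 2 and comes back at 8, and brings in the C4 bromine by bromination and dehydrobromination of a vinyl group instead of from the ketone. Stille coupling of 2 with tributyl(vinyl)stannane (Pd(PPh3)4, toluene, 100 °C) should give 1-tosyl-3-vinylpyrrole-2-carbaldehyde F4. Ramirez olefination as in step 3 would give 2-(2,2-dibromovinyl)-1-tosyl-3-vinylpyrrole F5. Bromine in CH2Cl2 at −78 °C should add to the electron-richer vinyl group to give racemic 3-(1,2-dibromoethyl)-2-(2,2-dibromovinyl)-1-tosylpyrrole F6. DBU in THF at 0 °C would then remove the benzylic-type hydrogen together with the primary bromide, as in the standard preparation of α-bromostyrenes, to give 8.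

Step 7. The free N–H indole may be brominated a second time at C2, or the 3-bromoindole may decompose by oxidation or under traces of acid during reaction and work-up. The fallback sets out from 10 and comes back at 12, with the order of the last two operations reversed. The N-sulfonylindole 10 would be brominated at C3 with Br2 in CH2Cl2 at rt, where the sulfonyl group slows the ring enough that the reaction should stop after one substitution, to give 3,4,6-tribromo-1-tosylindole F7. Cs2CO3 in MeOH/THF would then release 12 from a basic medium free of electrophilic bromine and acid.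

**Further compounds**

F1 | step 5 | 1-[1-tosyl-2-[(E)-2-(4,4,5,5-tetramethyl-1,3,2-dioxaborolan-2-yl)vinyl]pyrrol-3-yl]ethanone | CC(=O)c1ccn(S(=O)(=O)c2ccc(C)cc2)c1/C=C/B1OC(C)(C)C(C)(C)O1
F2 | step 5 | 3-(1-bromovinyl)-1-tosyl-2-[(E)-2-(4,4,5,5-tetramethyl-1,3,2-dioxaborolan-2-yl)vinyl]pyrrole | C=C(Br)c1ccn(S(=O)(=O)c2ccc(C)cc2)c1/C=C/B1OC(C)(C)C(C)(C)O1
F3 | step 5 | 4-bromo-6-(4,4,5,5-tetramethyl-1,3,2-dioxaborolan-2-yl)-1-tosylindole | CC1(C)OB(OC1(C)C)c1cc(Br)c2ccn(S(=O)(=O)c3ccc(C)cc3)c2c1
F4 | step 4 | 1-tosyl-3-vinylpyrrole-2-carbaldehyde | C=Cc1ccn(S(=O)(=O)c2ccc(C)cc2)c1C=O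
F5 | step 4 | 2-(2,2-dibromovinyl)-1-tosyl-3-vinylpyrrole | C=Cc1ccn(S(=O)(=O)c2ccc(C)cc2)c1C=C(Br)Br
F6 | step 4 | 3-(1,2-dibromoethyl)-2-(2,2-dibromovinyl)-1-tosylpyrrole (racemic) | BrCC(Br)c1ccn(S(=O)(=O)c2ccc(C)cc2)c1C=C(Br)Br
F7 | step 7 | 3,4,6-tribromo-1-tosylindole | Brc1cc(Br)c2c(Br)cn(S(=O)(=O)c3ccc(C)cc3)c2c1
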